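(The data are calculated for substances that don't exist.)

Start from the leftover: in the elm run, which is the flask asked about, a third of the solid substrate still lies undissolved at 300 min, and product has stopped near 16.9%. The suspects are these: solid substrate dissolves to starting material, free enzyme turns that through complex into product, and free enzyme may unfold.

| setting | elm | birch | flask |
|---|---|---|---|
| solid substrate | 0.050 M | 0.075 M | 0.050 M |
| free enzyme | 36 µM | 36 µM | 36 µM |
| temperature | 25 °C | 10 °C | 25 °C |
| remark | the very flask that is asked about, followed so far | run made earlier |  |
| time |  |  | 5.0 h |

- elm (time / min: product / %, solid substrate / %): 40.0: 10.1, 54.7; 80.0: 14.5, 40.3; 120: 16.1, 35.7; 180: 16.6, 33.7; 240: 16.5, 33.4; 300: 16.9, 33.3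
- birch (time / min: product / %, solid substrate / %): 1.00: 0, 98.8; 1.33: 0.2, 97.7; 2.00: 0.1, 97.4; 3.00: 0.3, 96.1; 5.00: 0.3, 93.8; 8.00: 1.1, 90.7; 12.0: 1.7, 86.3

(scatter of a reading: 0.3 percentage points)

* product, in percent of the solid substrate first charged, at 5.0 h
* which option adds most product ("none" when 2 percentage points or less is all one gets) (Thursday's / Monday's / Wednesday's / Saturday's / none)
* product present, with what was taken out counted in, in percent of the solid substrate first charged, after Wednesday's
* product present, with what was taken out counted in, in percent of the solid substrate first charged, after Saturday's

- Thursday's: at 5.0 h raise the temperature by 15 K, then wait 2.5 h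
- Monday's: at 5.0 h add free enzyme, 50.0% of the amount charged, then wait 2.5 h
- Wednesday's: change nothing and wait 2.5 h more
- Saturday's: at 5.0 h take out 90% of the product then present, then wait 2.5 h

- as a solid, counted per litre of solution: solid substrate
- what is taken out of product is counted as made
- on the list of suspects stand: free enzyme -> unfolded enzyme; starting material + free enzyme <-> complex; complex <-> free enzyme + product; solid substrate <-> starting material
- at the start none of the solid substrate is in solution
- additions bring no volume worth counting

Turn the question round: suppose product stopped through loss of free enzyme, so that taking product out brings nothing. Then product should keep its own clock, not the solid's. So test this on the elm run by taking each reading's distance from its last value. Between the first two readings the solid's distance falls by a factor of 3.06 and product's by 2.83, close together, so the two seem to keep one clock.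

I therefore read the stop as a balance. The complex can hold at most 0.0720% of the charge, so leave it out; dissolved starting material is then 49.8%. The last elm readings give 0.339, the balance ratio (an equilibrium constant): c(product) over c(starting material) once product stands still. Use it on the flask: I expect c(starting material) to hold near its level while solid remains, so product should climb back after Saturday's removal. In the last elm reading the solid left exceeds the refill, so I reckon 32.1% counted in, provided enough free enzyme lives. Watch that climb.

The forecast gives 16.7% (16.3% to 17.1%) now, 16.8% (16.3% to 17.4%) after Wednesday's, and 31.5% (22% to 32.5%) after Saturday's, below mine, and it chooses Saturday's: “So I take this as equilibrium with live enzyme.”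

The flask gives 16.8% now, 16.8% after Wednesday's and 29.1% after Saturday's, and Saturday's adds most, 12 percentage points.

    free enzyme → unfolded enzyme (k = 1.30 × 10⁻⁴ s⁻¹, Ea = 257 kJ mol⁻¹)
    starting material + free enzyme ⇌ complex (K = 16.0 M⁻¹, k = 470 M⁻¹ s⁻¹, Ea = 38.0 kJ mol⁻¹, ΔH = −40.0 kJ mol⁻¹)
    complex ⇌ free enzyme + product (K = 0.0210 M, k = 1.50 s⁻¹, Ea = 68.0 kJ mol⁻¹, ΔH = −30.0 kJ mol⁻¹)
    solid substrate ⇌ starting material, rate k4*(cs4 - [starting material]) while solid is left; crystals form when [starting material] > cs4 (solubility = 25.0 mM, k = 6.90 × 10⁻⁴ s⁻¹)
    (constants at 25 °C)

By dissolving alone the gap to solubility halves in 16.7 min, shorter than the half-life of free enzyme by unfolding, 89 min. In the flask at 300 min, 17.7% of the catalyst can still turn over, and the backward rate of complex to free enzyme and product is 99.9% of the forward. The neighbour flask with 0.013 M of solid substrate ends with 0% of it as solid, so 0.339 gives 25.3% product there, and that flask holds 25.1%.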